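**Retrosynthetic overview**
- The strategy rests on ring A: three different oxygens (ring oxygen O1 on C8a, OMe on C7, free OH on C5) with the prenyl group on C8 between C8a and C7. Prenylating a preformed phloroglucinol would not place it there selectively, so ring A is built from acyclic carbons.
- Ring A (formed first): Danheiser benzannulation of 3-ethoxycyclobutenone with a prenyl-substituted methoxyalkyne forms C8–C8a, C6–C7 and C4a–C8a. It gives a phenol (future O1), OMe at C7, OEt at C5, and C4a as the only free ortho position.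
- C4a–C4: MOM-directed ortho-lithiation and acylation with the cinnamic N-methoxy-N-methylamide made from 2,4,6-trimethoxybenzaldehyde; ring B is bought intact.
- Ring C (formed second): MOM removal, then catalytic asymmetric oxa-Michael closure O1–C2 sets 2S; the chelated 5-O-ethyl ether is cleaved last.

Key step: step 3

Assumption (chemistry): the pseudoenantiomer of the 9-amino-9-deoxy-epi thiourea (quinine- or quinidine-derived) that gives the 2S flavanone is assigned by a trial and used in step 8.

**Step 1**
Reactants: 1 ethoxyacetylene; 2 acetyl chloride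
Product: 4 3-ethoxycyclobut-2-en-1-one, via ketene 3 (not isolated)
Conditions: Et3N, Et2O/hexanes, slow addition of 2 at 0 °C, then rt
Reagents that add atoms: none
Why: Dehydrochlorination of acetyl chloride gives ketene, which the electron-rich alkyne should trap in a [2+2] cycloaddition; the nucleophilic terminal carbon bonds to the ketene carbonyl carbon, so the ethoxy group ends at C3.

**Step 2**
Reactants: 5 chloroacetaldehyde dimethyl acetal; 6 prenyl bromide
Product: 8 1-methoxy-5-methylhex-4-en-1-yne, via lithium methoxyacetylide 7 (not isolated)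
Conditions: LiNEt2 (3.0 equiv, from n-BuLi and Et2NH), THF, 0 °C; then 6, DMPU, −78 °C → rt
Reagents that add atoms: none
Why: Successive eliminations of methanol and HCl by three equivalents of amide give the lithium acetylide of methoxyacetylene, which should undergo SN2 alkylation at the primary carbon of the allylic bromide; no excess base remains to isomerise the skipped enyne.

**Step 3**
Reactants: 4 3-ethoxycyclobut-2-en-1-one; 8 1-methoxy-5-methylhex-4-en-1-yne
Product: 13 5-ethoxy-3-methoxy-2-(3-methylbut-2-en-1-yl)phenol, via vinylketene 9 (not isolated), via vinylcyclobutenone 10 (not isolated), via dienylketene 11 (not isolated), via cyclohexadienone 12 (not isolated)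
Conditions: toluene, 80 °C → 110 °C (4 in slight excess); then K2CO3, MeOH, rt
Reagents that add atoms: none
Why: Heating opens 4 by 4π electrocyclic ring opening to vinylketene 9, whose ketene C=C adds [2+2] to ynol ether 8 (bonds C8–C8a and C6–C7) to give vinylcyclobutenone 10; a second 4π opening gives dienylketene 11, and 6π electrocyclic closure (C4a–C8a) followed by tautomerisation of dienone 12 should deliver phenol 13. This is the Danheiser benzannulation of a cyclobutenone with an alkoxyalkyne, a known route to resorcinol monoethers; a 3-alkoxycyclobutenone is a less usual ketene source and extends the product to a phloroglucinol. Ring A, the only ring formed, closes by the thermal 6π electrocyclisation of the dienylketene, and no stereocentre is created. The selectivity needed is the orientation of the ketene–alkyne addition: the ynol ether is polarised so that its prenyl-bearing carbon is nucleophilic and bonds to the ketene carbonyl carbon, which puts the prenyl group next to the phenol carbon and the methoxy group beyond it. The electron-rich alkyne is a far better ketenophile than the trisubstituted prenyl alkene, and a methoxyalkyne has no β-hydrogen for the retro-ene loss that limits ethoxyalkynes on heating. The closing basic methanolysis returns any product that excess vinylketene has O-acylated.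

**Step 4**
Reactants: 13 5-ethoxy-3-methoxy-2-(3-methylbut-2-en-1-yl)phenol
Product: 14 5-ethoxy-1-methoxy-3-(methoxymethoxy)-2-(3-methylbut-2-en-1-yl)benzene
Conditions: MOMCl, i-Pr2NEt, CH2Cl2, 0 °C → rt
Reagents that add atoms: chloromethyl methyl ether (MOMCl), COCCl
Why: O-alkylation of the phenol under non-acidic conditions protects the future O1 and installs the strongest ortho-directing group on the ring without touching the prenyl group.

**Step 5**
Reactants: 15 2,4,6-trimethoxybenzaldehyde; 16 diethyl [2-(methoxy(methyl)amino)-2-oxoethyl]phosphonate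
Product: 17 (E)-N-methoxy-N-methyl-3-(2,4,6-trimethoxyphenyl)prop-2-enamide
Conditions: NaH, THF, 0 °C → rt
Reagents that add atoms: none
Why: Horner–Wadsworth–Emmons olefination with a stabilised phosphonate anion should give the E-cinnamamide, an acyl donor with no acidic α-hydrogen.

**Step 6**
Reactants: 14 5-ethoxy-1-methoxy-3-(methoxymethoxy)-2-(3-methylbut-2-en-1-yl)benzene; 17 (E)-N-methoxy-N-methyl-3-(2,4,6-trimethoxyphenyl)prop-2-enamide
Product: 19 (E)-1-[6-ethoxy-4-methoxy-2-(methoxymethoxy)-3-(3-methylbut-2-en-1-yl)phenyl]-3-(2,4,6-trimethoxyphenyl)prop-2-en-1-one, via aryllithium 18 (not isolated)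
Conditions: n-BuLi, THF, 0 °C; then 17, THF, −78 °C → 0 °C; aq. NH4Cl
Reagents that add atoms: none
Why: Directed ortho-metalation should remove the ring hydrogen between OMOM and OEt (future C4a), the only free position ortho to the MOM group; 1,2-addition of the aryllithium to the N-methoxy-N-methylamide gives a chelated tetrahedral intermediate that releases the enone only on work-up (Weinreb ketone synthesis).

**Step 7**
Reactants: 19 (E)-1-[6-ethoxy-4-methoxy-2-(methoxymethoxy)-3-(3-methylbut-2-en-1-yl)phenyl]-3-(2,4,6-trimethoxyphenyl)prop-2-en-1-one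
Product: 20 (E)-1-[6-ethoxy-2-hydroxy-4-methoxy-3-(3-methylbut-2-en-1-yl)phenyl]-3-(2,4,6-trimethoxyphenyl)prop-2-en-1-one
Conditions: HCl (3 M aq.), MeOH/THF, rt
Reagents that add atoms: none
Why: Acetal exchange cleaves the MOM ether ortho to the carbonyl under dilute acid at room temperature; the freed phenol is hydrogen-bonded to the ketone, which should hold back both acid-induced chroman formation with the neighbouring prenyl group and uncatalysed ring closure.

**Step 8**
Reactants: 20 (E)-1-[6-ethoxy-2-hydroxy-4-methoxy-3-(3-methylbut-2-en-1-yl)phenyl]-3-(2,4,6-trimethoxyphenyl)prop-2-en-1-one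
Product: 21 (2S)-5-ethoxy-7-methoxy-8-(3-methylbut-2-en-1-yl)-2-(2,4,6-trimethoxyphenyl)-2,3-dihydro-4H-chromen-4-one
Conditions: 1-[3,5-bis(trifluoromethyl)phenyl]-3-(9-deoxy-epi-quinin-9-yl or 9-deoxy-epi-quinidin-9-yl)thiourea (10 mol %, the pseudoenantiomer that leads to the 2S series), toluene, rt
Reagents that add atoms: none
Why: Organocatalytic enantioselective intramolecular oxa-Michael addition (6-endo-trig) of a 2'-hydroxychalcone: the quinuclidine nitrogen activates the phenol while the thiourea hydrogen-bonds the enone carbonyl, so the phenoxide attacks one face of the β-carbon and C2 is set as S under catalyst control; the ethoxy group on the other ortho oxygen allows only the closure that places the prenyl group at C8.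

**Step 9**
Reactants: 21 (2S)-5-ethoxy-7-methoxy-8-(3-methylbut-2-en-1-yl)-2-(2,4,6-trimethoxyphenyl)-2,3-dihydro-4H-chromen-4-one
Product: 22 (2S)-5-hydroxy-7-methoxy-8-(3-methylbut-2-en-1-yl)-2-(2,4,6-trimethoxyphenyl)-2,3-dihydro-4H-chromen-4-one
Conditions: BCl3 (1.2 equiv), n-Bu4NI (1.2 equiv), CH2Cl2, −78 °C → −40 °C; pH 7 phosphate buffer
Reagents that add atoms: none
Why: Chelation-controlled ether cleavage: BCl3 binds between the C4 carbonyl and the peri 5-ethoxy oxygen and iodide removes the ethyl group by SN2 at low temperature, which should leave the four non-chelated methyl ethers, the prenyl alkene and the C2 stereocentre untouched.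

**Compound list**
1 | ethoxyacetylene | CCOC#C | starting material
2 | acetyl chloride | CC(=O)Cl | starting material
3 | ketene | C=C=O | intermediate
4 | 3-ethoxycyclobut-2-en-1-one | CCOC1=CC(=O)C1 | intermediate
5 | chloroacetaldehyde dimethyl acetal | COC(CCl)OC | starting material
6 | prenyl bromide (1-bromo-3-methylbut-2-ene) | CC(C)=CCBr | starting material
7 | lithium methoxyacetylide | [Li]C#COC | intermediate
8 | 1-methoxy-5-methylhex-4-en-1-yne | COC#CCC=C(C)C | intermediate
9 | 3-ethoxybuta-1,3-dien-1-one (vinylketene) | CCOC(=C)C=C=O | intermediate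
10 | 4-(1-ethoxyvinyl)-3-methoxy-2-(3-methylbut-2-en-1-yl)cyclobut-2-en-1-one (racemic) | CCOC(=C)C1C(OC)=C(CC=C(C)C)C1=O | intermediate
11 | 5-ethoxy-3-methoxy-2-(3-methylbut-2-en-1-yl)hexa-1,3,5-trien-1-one (dienylketene, ketene and ethoxyvinyl groups cis on the central alkene) | CCOC(=C)/C=C(OC)\C(CC=C(C)C)=C=O | intermediate
12 | 5-ethoxy-3-methoxy-2-(3-methylbut-2-en-1-yl)cyclohexa-2,4-dien-1-one | CCOC1=CC(OC)=C(CC=C(C)C)C(=O)C1 | intermediate
13 | 5-ethoxy-3-methoxy-2-(3-methylbut-2-en-1-yl)phenol | CCOc1cc(O)c(CC=C(C)C)c(OC)c1 | intermediate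
14 | 5-ethoxy-1-methoxy-3-(methoxymethoxy)-2-(3-methylbut-2-en-1-yl)benzene | CCOc1cc(OCOC)c(CC=C(C)C)c(OC)c1 | intermediate
15 | 2,4,6-trimethoxybenzaldehyde | COc1cc(OC)c(C=O)c(OC)c1 | starting material
16 | diethyl [2-(methoxy(methyl)amino)-2-oxoethyl]phosphonate | CCOP(=O)(OCC)CC(=O)N(C)OC | starting material
17 | (E)-N-methoxy-N-methyl-3-(2,4,6-trimethoxyphenyl)prop-2-enamide | COc1cc(OC)c(/C=C/C(=O)N(C)OC)c(OC)c1 | intermediate
18 | [6-ethoxy-4-methoxy-2-(methoxymethoxy)-3-(3-methylbut-2-en-1-yl)phenyl]lithium | CCOc1cc(OC)c(CC=C(C)C)c(OCOC)c1[Li] | intermediate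
19 | (E)-1-[6-ethoxy-4-methoxy-2-(methoxymethoxy)-3-(3-methylbut-2-en-1-yl)phenyl]-3-(2,4,6-trimethoxyphenyl)prop-2-en-1-one | CCOc1cc(OC)c(CC=C(C)C)c(OCOC)c1C(=O)/C=C/c1c(OC)cc(OC)cc1OC | intermediate
20 | (E)-1-[6-ethoxy-2-hydroxy-4-methoxy-3-(3-methylbut-2-en-1-yl)phenyl]-3-(2,4,6-trimethoxyphenyl)prop-2-en-1-one | CCOc1cc(OC)c(CC=C(C)C)c(O)c1C(=O)/C=C/c1c(OC)cc(OC)cc1OC | intermediate
21 | (2S)-5-ethoxy-7-methoxy-8-(3-methylbut-2-en-1-yl)-2-(2,4,6-trimethoxyphenyl)-2,3-dihydro-4H-chromen-4-one | COc1cc(OC)c([C@@H]2CC(=O)c3c(OCC)cc(OC)c(CC=C(C)C)c3O2)c(OC)c1 | intermediate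
22 | (2S)-5-hydroxy-7-methoxy-8-(3-methylbut-2-en-1-yl)-2-(2,4,6-trimethoxyphenyl)-2,3-dihydro-4H-chromen-4-one | COc1cc(OC)c([C@@H]2CC(=O)c3c(O)cc(OC)c(CC=C(C)C)c3O2)c(OC)c1 | target

**Step count**
Total: 9 steps. Longest linear sequence: 7 steps (step 1 or 2, then steps 3, 4, 6, 7, 8, 9).

**Steps most likely to fail**

Step 3. The vinylogous-ester character of 4 may slow its electrocyclic opening, so that at the temperature needed the ketene dimerises or acylates the product faster than alkyne 8 intercepts it. The fallback generates the same vinylketene 9 at room temperature by another route. Commercial ethyl (E)-3-ethoxybut-2-enoate F1 is saponified (NaOH, EtOH/H2O, then careful acidification) to (E)-3-ethoxybut-2-enoic acid F2, which oxalyl chloride and catalytic DMF in CH2Cl2 convert into (E)-3-ethoxybut-2-enoyl chloride F3. Slow addition of F3 to Et3N and alkyne 8 in CH2Cl2 at room temperature should cause 1,4-dehydrochlorination to 9 and [2+2] capture to vinylcyclobutenone 10. Exchange of the solvent for toluene and heating to 80 °C should then complete ring opening and 6π closure. The fallback sets out from 8 and returns to the route at 13.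

Step 8. Conjugate addition to an enone whose β-aryl group is very electron-rich and doubly ortho-substituted may be slow, and reversible ring opening under the basic catalyst may erode the enantiomeric purity. The fallback separates ring closure from stereocontrol. Chalcone 20 is cyclised without stereocontrol (NaOAc, EtOH, reflux) to racemic 5-ethoxy-7-methoxy-8-(3-methylbut-2-en-1-yl)-2-(2,4,6-trimethoxyphenyl)chroman-4-one F4. F4 is then resolved kinetically by asymmetric transfer hydrogenation (Cp*RhCl[(R,R)-TsDPEN], HCO2H/Et3N, EtOAc, rt, stopped near half conversion). The catalyst antipode is chosen so that the 2R enantiomer is reduced, as expected for the (R,R)-ligand, to the cis alcohol (2R,4R)-5-ethoxy-7-methoxy-8-(3-methylbut-2-en-1-yl)-2-(2,4,6-trimethoxyphenyl)chroman-4-ol F5. The unreduced 2S ketone is separated by chromatography; the prenyl alkene is not touched by transfer hydrogenation. The fallback sets out from 20 and returns at 21.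

Step 9. The Lewis acid may promote heterolysis of the C2–O1 bond, which is benzylic to the trimethoxyphenyl ring, leading to racemisation or ring opening; hydrohalogenation of the prenyl alkene or loss of a second methyl ether are further risks. The fallback moves the dealkylation to a stage without a stereocentre. MOM chalcone 19 is treated with BCl3 (excess) and n-Bu4NI in CH2Cl2 (−78 °C → 0 °C), removing both the MOM and the ethyl group to give (E)-1-[2,6-dihydroxy-4-methoxy-3-(3-methylbut-2-en-1-yl)phenyl]-3-(2,4,6-trimethoxyphenyl)prop-2-en-1-one F6. TBSCl and imidazole in CH2Cl2 at 0 °C should silylate the less hindered hydroxyl, the one not flanked by the prenyl group, to give (E)-1-[6-(tert-butyldimethylsilyloxy)-2-hydroxy-4-methoxy-3-(3-methylbut-2-en-1-yl)phenyl]-3-(2,4,6-trimethoxyphenyl)prop-2-en-1-one F7. The thiourea-catalysed oxa-Michael closure of step 8 then gives (2S)-5-(tert-butyldimethylsilyloxy)-7-methoxy-8-(3-methylbut-2-en-1-yl)-2-(2,4,6-trimethoxyphenyl)-2,3-dihydro-4H-chromen-4-one F8. HF·pyridine in THF at 0 °C removes the silyl group under nearly neutral conditions. The fallback sets out from 19 and returns at 22.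

**Further compounds**
F1 | step 3 | ethyl (E)-3-ethoxybut-2-enoate | CCO/C(C)=C/C(=O)OCC
F2 | step 3 | (E)-3-ethoxybut-2-enoic acid | CCO/C(C)=C/C(=O)O
F3 | step 3 | (E)-3-ethoxybut-2-enoyl chloride | CCO/C(C)=C/C(=O)Cl
F4 | step 8 | racemic 5-ethoxy-7-methoxy-8-(3-methylbut-2-en-1-yl)-2-(2,4,6-trimethoxyphenyl)chroman-4-one | COc1cc(OC)c(C2CC(=O)c3c(OCC)cc(OC)c(CC=C(C)C)c3O2)c(OC)c1
F5 | step 8 | (2R,4R)-5-ethoxy-7-methoxy-8-(3-methylbut-2-en-1-yl)-2-(2,4,6-trimethoxyphenyl)chroman-4-ol | COc1cc(OC)c([C@H]2C[C@@H](O)c3c(OCC)cc(OC)c(CC=C(C)C)c3O2)c(OC)c1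
F6 | step 9 | (E)-1-[2,6-dihydroxy-4-methoxy-3-(3-methylbut-2-en-1-yl)phenyl]-3-(2,4,6-trimethoxyphenyl)prop-2-en-1-one | COc1cc(O)c(C(=O)/C=C/c2c(OC)cc(OC)cc2OC)c(O)c1CC=C(C)C
F7 | step 9 | (E)-1-[6-(tert-butyldimethylsilyloxy)-2-hydroxy-4-methoxy-3-(3-methylbut-2-en-1-yl)phenyl]-3-(2,4,6-trimethoxyphenyl)prop-2-en-1-one | COc1cc(O[Si](C)(C)C(C)(C)C)c(C(=O)/C=C/c2c(OC)cc(OC)cc2OC)c(O)c1CC=C(C)C
F8 | step 9 | (2S)-5-(tert-butyldimethylsilyloxy)-7-methoxy-8-(3-methylbut-2-en-1-yl)-2-(2,4,6-trimethoxyphenyl)-2,3-dihydro-4H-chromen-4-one | COc1cc(OC)c([C@@H]2CC(=O)c3c(O[Si](C)(C)C(C)(C)C)cc(OC)c(CC=C(C)C)c3O2)c(OC)c1
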